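**Plan**

- Numbering used throughout (daucane): C1 = quaternary carbon bearing the angular methyl (C15), C2/C3 = CH2, C4 = C(OH)(i-Pr), C5 = ring-fusion CH, C6 = CH–O, C7 = CH2, C8 = C(OH)CH3, C9=C10; ring A = cyclopentane (C1–C5), ring B = cycloheptene (C1, C5–C10); β = face of the angular methyl, α = face of H5.
- Retrosynthesis: cut the ester C6–O and the C8–CH3 bond; read the allylic alcohol C10=C9–C8(OH) of ring B as the transposed form of a ring-B 1,3-dione (C8, C10) and the C6 oxygen as a silyl group; trace the angular methyl to a CH2–SiMe2–O tether on the C4 oxygen.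
- Key cut: C8–C9 and C5–C6 at once. C8 and C10 stand 1,3 at carbonyl level with C6 β to C8, so ring B is the (3+4) sum of the three-carbon unit C6–C7–C8 (a Z β-silyl acryloylsilane) and the four-carbon unit C9–C10–C1=C5 (methyl ketone enolate of an acetylcyclopentene).
- Forward: ring A by aldol condensation; ring B by one anionic cascade (Brook shift, cyclopropanolate, oxy-Cope expansion from three to seven atoms) that ends by closing a temporary siloxane ring C across C1 and C4; then tether removal, dione transposition, methyl addition, Si-to-O exchange, esterification.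
- Stereochemistry: C4 from (R)-2-hydroxy-3-methylbutanoic acid (retentive alkylation through its pivalaldehyde acetal); C5 by bond formation anti to i-Pr; C6 from the Z alkene through the boat oxy-Cope; C1 from the β tether (trans fusion); C8 by β-face methyl addition; C6–O by retentive C–Si oxidation.

Key step: step 11

Remark: compounds 1, 3, 10 and 24 and all reagents are taken as commercially available; the lactol carbon of 6 and the C10 carbinol of 20 are epimer mixtures of no consequence, because both centres are destroyed in the same step.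

**Route**

Step 1
Reactants: 1 (2R)-2-hydroxy-3-methylbutanoic acid
Product: 2 (2R,5R)-2-tert-butyl-5-(propan-2-yl)-1,3-dioxolan-4-one (cis)
Conditions: t-BuCHO, p-TsOH (cat.), pentane, reflux, water separator; cis isomer purified by crystallization
Reagents that add atoms: 2,2-dimethylpropanal (pivalaldehyde), CC(C)(C)C=O
Why: Acid-catalysed acetalization of the α-hydroxy acid under equilibrating conditions should give the cis dioxolanone, whose acetal centre stores the chirality of C5 for the next step.

Step 2
Reactants: 3 2-(3-chloropropyl)-2-methyl-1,3-dioxolane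
Product: 4 2-(3-iodopropyl)-2-methyl-1,3-dioxolane
Conditions: NaI, acetone, reflux
Reagents that add atoms: sodium iodide, [Na+].[I-]
Why: Finkelstein halide exchange, driven by precipitation of NaCl, provides an iodide reactive enough for the hindered enolate of step 3.

Step 3
Reactants: 2 (2R,5R)-2-tert-butyl-5-(propan-2-yl)-1,3-dioxolan-4-one; 4 2-(3-iodopropyl)-2-methyl-1,3-dioxolane
Product: 5 (2R,5R)-2-tert-butyl-5-[3-(2-methyl-1,3-dioxolan-2-yl)propyl]-5-(propan-2-yl)-1,3-dioxolan-4-one
Conditions: LiN(i-Pr)2, THF, −78 °C; then 4, DMPU, −78 → −20 °C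
Reagents that add atoms: none
Why: Enolate alkylation with self-regeneration of the stereocentre: the iodide should enter trans to the tert-butyl group, so the chain takes the place of the former hydrogen with retention and fixes the C4 carbinol centre of the target.

Step 4
Reactants: 5 (2R,5R)-2-tert-butyl-5-[3-(2-methyl-1,3-dioxolan-2-yl)propyl]-5-(propan-2-yl)-1,3-dioxolan-4-one
Product: 7 (2R)-2-hydroxy-6-oxo-2-(propan-2-yl)heptanal, via lactol 6 (not isolated)
Conditions: (i-Bu)2AlH, CH2Cl2, −78 °C; then 1 M HCl, THF, 25 °C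
Reagents that add atoms: water, O
Why: Hydride reduction of the lactone carbonyl stops at the lactol, and acid hydrolysis of both acetals releases the aldehyde and the methyl ketone; the quaternary carbinol has no α-hydrogen and cannot epimerize.

Step 5
Reactants: 7 (2R)-2-hydroxy-6-oxo-2-(propan-2-yl)heptanal
Product: 8 1-[(3R)-3-hydroxy-3-(propan-2-yl)cyclopent-1-en-1-yl]ethan-1-one
Conditions: piperidine (cat.), AcOH (cat.), toluene, 25 → 50 °C
Reagents that add atoms: none
Why: Intramolecular aldol condensation (5-enolexo): only the ketone can enolize, its CH2 closes ring A onto the non-enolizable aldehyde, and dehydration gives the conjugated acetylcyclopentene without touching the stereocentre.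

Step 6
Reactants: 8 1-[(3R)-3-hydroxy-3-(propan-2-yl)cyclopent-1-en-1-yl]ethan-1-one
Product: 9 1-[(3R)-3-{[(bromomethyl)dimethylsilyl]oxy}-3-(propan-2-yl)cyclopent-1-en-1-yl]ethan-1-one
Conditions: BrCH2SiMe2Cl, imidazole, CH2Cl2, 0 → 25 °C
Reagents that add atoms: (bromomethyl)chlorodimethylsilane, C[Si](C)(Cl)CBr
Why: O-Silylation of the tertiary allylic alcohol installs the one-carbon tether (the future angular methyl carbon C15) on the β oxygen of C4.

Step 7
Reactants: 10 tert-butyldimethyl(prop-2-yn-1-yloxy)silane
Product: 11 tert-butyl({3-[dimethyl(phenyl)silyl]prop-2-yn-1-yl}oxy)dimethylsilane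
Conditions: n-BuLi, THF, −78 °C; then PhMe2SiCl, −78 → 0 °C
Reagents that add atoms: chlorodimethyl(phenyl)silane, C[Si](C)(Cl)c1ccccc1
Why: C-Silylation of the lithium acetylide introduces the arylsilyl group that later serves as the masked C6 hydroxyl.

Step 8
Reactants: 11 tert-butyl({3-[dimethyl(phenyl)silyl]prop-2-yn-1-yl}oxy)dimethylsilane
Product: 12 1-[tert-butyl(dimethyl)silyl]-3-[dimethyl(phenyl)silyl]prop-2-yn-1-ol (racemic)
Conditions: s-BuLi, THF, −78 → −45 °C; then AcOH
Reagents that add atoms: none
Why: Retro-Brook rearrangement: lithiation at the propargylic O-bearing carbon is followed by 1,2-migration of silicon from oxygen to carbon, driven by formation of the lithium alkoxide.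

Step 9
Reactants: 12 1-[tert-butyl(dimethyl)silyl]-3-[dimethyl(phenyl)silyl]prop-2-yn-1-ol
Product: 13 (2Z)-1-[tert-butyl(dimethyl)silyl]-3-[dimethyl(phenyl)silyl]prop-2-en-1-ol (racemic)
Conditions: H2 (1 atm), Pd/CaCO3 poisoned with Pb(OAc)2, quinoline, hexane/EtOAc, 25 °C
Reagents that add atoms: none
Why: Syn semihydrogenation of the alkyne on the poisoned palladium surface sets the Z alkene that later controls C6.

Step 10
Reactants: 13 (2Z)-1-[tert-butyl(dimethyl)silyl]-3-[dimethyl(phenyl)silyl]prop-2-en-1-ol
Product: 14 (2Z)-1-[tert-butyl(dimethyl)silyl]-3-[dimethyl(phenyl)silyl]prop-2-en-1-one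
Conditions: Dess–Martin periodinane, pyridine, CH2Cl2, 0 °C, in the dark
Reagents that add atoms: none
Why: Dess–Martin oxidation of the α-silyl allylic alcohol gives the acylsilane under non-basic, non-nucleophilic conditions that should preserve the Z geometry.

Step 11
Reactants: 9 1-[(3R)-3-{[(bromomethyl)dimethylsilyl]oxy}-3-(propan-2-yl)cyclopent-1-en-1-yl]ethan-1-one; 14 (2Z)-1-[tert-butyl(dimethyl)silyl]-3-[dimethyl(phenyl)silyl]prop-2-en-1-one
Product: 17 8-[(tert-butyldimethylsilyl)oxy]-6α-[dimethyl(phenyl)silyl]-14-nordauc-7-en-10-one whose C15 is joined through SiMe2 to the 4β oxygen (trans-fused 5α-H), via cyclopropanolate 15 (not isolated), via ring-B enolate 16 (not isolated)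
Conditions: LiN(i-Pr)2 (1.05 equiv), THF, −80 °C; then 14, −80 → −30 °C; then DMPU, −30 → 25 °C
Reagents that add atoms: none
Why: Proposed new method: the lithium dienolate of 9 adds through its methyl carbon (C9) to the acylsilane carbonyl (C8) of 14, the alkoxide triggers a 1,2-Brook shift of the tert-butyldimethylsilyl group to oxygen, and the siloxyallyl anion closes on the C10 carbonyl (3-exo-trig) to the cis-dialkenylcyclopropanolate 15, whose anion-accelerated oxy-Cope rearrangement through a boat transition state forms C5–C6 and expands the three-membered ring to ring B as the C1=C10 enolate 16; 16 then displaces bromide from the tether on the C4 oxygen (6-exo-tet, at carbon because O-attack would need an eight-membered ring), closing ring C. The closest known reactions are the Brook rearrangement-mediated (3+4) annulation of β-silyl acryloylsilanes with lithium enolates of 1-acetylcycloalkenes and the silicon-tethered (halomethylsilyl ether) delivery of an angular methyl carbon cis to a hydroxyl; the new element is their coupling in one cascade with enolate C-alkylation as the terminating event. C5 is set by C6 bonding to the cyclopentene face that carries the C4 oxygen, anti to the larger isopropyl group, which requires that the cyclopropanolate forms reversibly or that the two diastereomeric boats differ enough in energy. C6 follows stereospecifically from the Z alkene of 14, whose inward silyl group ends cis to H5 (α), and C1 is fixed by the tether, which can reach only the β face and so enforces the trans ring fusion that a free alkylation would not be expected to give. The step needs kinetic deprotonation of the methyl group, 1,2-addition to the acylsilane and survival of the bromomethylsilyl ether until 16 forms, which the low temperature, the electrophilic acylsilane carbonyl and the eight-membered geometry of any earlier intramolecular displacement should secure.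

Step 12
Reactants: 17 siloxane-bridged silyl enol ether ketone
Product: 18 6α-[dimethyl(phenyl)silyl]-4β-hydroxy-14-nordaucane-8,10-dione
Conditions: Bu4NF (6 equiv), DMF, 75 °C; then aq. NaH2PO4
Reagents that add atoms: none
Why: Fluoride cleaves the silyl enol ether to the 1,3-dione enolate and then attacks the tether silicon, whose C15–Si bond is broken by protodesilylation (fluoride-promoted cleavage of an alkyl(alkoxy)silane), so C15 becomes the β angular methyl and the C4 hydroxyl is freed while the oxygen-free arylsilyl group on C6 should stay.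

Step 13
Reactants: 18 6α-[dimethyl(phenyl)silyl]-4β-hydroxy-14-nordaucane-8,10-dione
Product: 19 6α-[dimethyl(phenyl)silyl]-4β-hydroxy-8-methoxy-14-nordauc-8-en-10-one
Conditions: MeOH, p-TsOH (cat.), 3 Å molecular sieves, 25 °C
Reagents that add atoms: methanol, CO
Why: Acid-catalysed enol etherification of the cyclic 1,3-dione under equilibrating conditions should place the methoxy group on C8, because the C10 carbonyl is flanked by the quaternary C1 (the selectivity known for 4,4-disubstituted cyclohexane-1,3-diones).

Step 14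
Reactants: 19 6α-[dimethyl(phenyl)silyl]-4β-hydroxy-8-methoxy-14-nordauc-8-en-10-one
Product: 21 6α-[dimethyl(phenyl)silyl]-4β-hydroxy-14-nordauc-9-en-8-one, via allylic alcohol 20 (not isolated)
Conditions: (i-Bu)2AlH (3 equiv), CH2Cl2, −78 → 0 °C; then 1 M HCl, THF, 0 °C
Reagents that add atoms: water, O
Why: Stork–Danheiser transposition: 1,2-reduction of the vinylogous ester at C10 followed by acid ionizes the allylic alcohol and hydrolyses the enol ether, leaving the C8 ketone conjugated to the new C9=C10 bond, so the C10 carbinol configuration is irrelevant.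

Step 15
Reactants: 21 6α-[dimethyl(phenyl)silyl]-4β-hydroxy-14-nordauc-9-en-8-one
Product: 22 6α-[dimethyl(phenyl)silyl]dauc-9-ene-4β,8α-diol
Conditions: CeCl3 (anhydrous), MeLi (3 equiv), THF, −78 °C
Reagents that add atoms: methyllithium, [Li]C
Why: 1,2-Addition of the methylcerium reagent to the enolizable enone should occur on the β face, opposite the large α silyl group on C6, giving the 8α-hydroxy-8β-methyl centre.

Step 16
Reactants: 22 6α-[dimethyl(phenyl)silyl]dauc-9-ene-4β,8α-diol
Product: 23 dauc-9-ene-4β,6α,8α-triol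
Conditions: KH, t-BuOOH, DMF, 25 °C; then Bu4NF, 70 °C
Reagents that add atoms: tert-butyl hydroperoxide, CC(C)(C)OO
Why: Tamao–Fleming oxidation under basic peroxide conditions converts C6–Si into C6–OH with retention (α) and spares the alkene and the acid-labile tertiary allylic alcohol.

Step 17
Reactants: 23 dauc-9-ene-4β,6α,8α-triol; 24 4-acetoxybenzoyl chloride
Product: 25 4β,8α-dihydroxydauc-9-en-6α-yl 4-acetoxybenzoate
Conditions: pyridine, DMAP (cat.), CH2Cl2, 0 → 25 °C
Reagents that add atoms: none
Why: DMAP-catalysed acylation takes the only secondary hydroxyl (C6) with retention, the two tertiary hydroxyls being unreactive under these conditions.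

Step 18
Reactants: 25 4β,8α-dihydroxydauc-9-en-6α-yl 4-acetoxybenzoate
Product: 26 4β,8α-dihydroxydauc-9-en-6α-yl 4-hydroxybenzoate (target)
Conditions: pyrrolidine (2 equiv), CH2Cl2, 0 °C
Reagents that add atoms: none
Why: Aminolysis of the aryl acetate (an activated phenyl ester) should be much faster than attack on the hindered secondary benzoate, freeing the phenol.

**Compound list**

1 | (2R)-2-hydroxy-3-methylbutanoic acid | CC(C)[C@@H](O)C(=O)O | starting material
2 | (2R,5R)-2-tert-butyl-5-(propan-2-yl)-1,3-dioxolan-4-one | CC(C)[C@H]1O[C@@H](C(C)(C)C)OC1=O | intermediate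
3 | 2-(3-chloropropyl)-2-methyl-1,3-dioxolane | CC1(CCCCl)OCCO1 | starting material
4 | 2-(3-iodopropyl)-2-methyl-1,3-dioxolane | CC1(CCCI)OCCO1 | intermediate
5 | (2R,5R)-2-tert-butyl-5-[3-(2-methyl-1,3-dioxolan-2-yl)propyl]-5-(propan-2-yl)-1,3-dioxolan-4-one | CC(C)[C@@]1(CCCC2(C)OCCO2)O[C@@H](C(C)(C)C)OC1=O | intermediate
6 | (2R,5R)-2-tert-butyl-5-[3-(2-methyl-1,3-dioxolan-2-yl)propyl]-5-(propan-2-yl)-1,3-dioxolan-4-ol (lactol, C4 epimers) | CC(C)[C@@]1(CCCC2(C)OCCO2)O[C@@H](C(C)(C)C)OC1O | intermediate
7 | (2R)-2-hydroxy-6-oxo-2-(propan-2-yl)heptanal | CC(C)[C@@](O)(C=O)CCCC(C)=O | intermediate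
8 | 1-[(3R)-3-hydroxy-3-(propan-2-yl)cyclopent-1-en-1-yl]ethan-1-one | CC(C)[C@]1(O)CCC(C(C)=O)=C1 | intermediate
9 | 1-[(3R)-3-{[(bromomethyl)dimethylsilyl]oxy}-3-(propan-2-yl)cyclopent-1-en-1-yl]ethan-1-one | CC(C)[C@]1(O[Si](C)(C)CBr)CCC(C(C)=O)=C1 | intermediate
10 | tert-butyldimethyl(prop-2-yn-1-yloxy)silane | C#CCO[Si](C)(C)C(C)(C)C | starting material
11 | tert-butyl({3-[dimethyl(phenyl)silyl]prop-2-yn-1-yl}oxy)dimethylsilane | CC(C)(C)[Si](C)(C)OCC#C[Si](C)(C)c1ccccc1 | intermediate
12 | 1-[tert-butyl(dimethyl)silyl]-3-[dimethyl(phenyl)silyl]prop-2-yn-1-ol (racemic) | CC(C)(C)[Si](C)(C)C(O)C#C[Si](C)(C)c1ccccc1 | intermediate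
13 | (2Z)-1-[tert-butyl(dimethyl)silyl]-3-[dimethyl(phenyl)silyl]prop-2-en-1-ol (racemic) | CC(C)(C)[Si](C)(C)C(O)/C=C\[Si](C)(C)c1ccccc1 | intermediate
14 | (2Z)-1-[tert-butyl(dimethyl)silyl]-3-[dimethyl(phenyl)silyl]prop-2-en-1-one | CC(C)(C)[Si](C)(C)C(=O)/C=C\[Si](C)(C)c1ccccc1 | intermediate
15 | lithium cis-1,2-dialkenylcyclopropanolate (cyclopropane C8–C9–C10; O-silyl on C8, O-lithium on C10) | [Li+].CC(C)[C@]1(O[Si](C)(C)CBr)CCC(=C1)[C@]2([O-])C[C@]2(O[Si](C)(C)C(C)(C)C)/C=C\[Si](C)(C)c3ccccc3 | intermediate
16 | lithium C1=C10 enolate of the ring-expanded bicycle (5α-H, 6α-silyl, tether still open) | [Li+].CC(C)[C@]1(O[Si](C)(C)CBr)CCC2=C([O-])CC(O[Si](C)(C)C(C)(C)C)=C[C@H]([Si](C)(C)c3ccccc3)[C@@H]12 | intermediate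
17 | 8-[(tert-butyldimethylsilyl)oxy]-6α-[dimethyl(phenyl)silyl]-14-nordauc-7-en-10-one with C15 joined through SiMe2 to the 4β oxygen | CC(C)[C@]1(O[Si](C)(C)C2)CC[C@@]23C(=O)CC(O[Si](C)(C)C(C)(C)C)=C[C@H]([Si](C)(C)c4ccccc4)[C@@H]13 | intermediate
18 | 6α-[dimethyl(phenyl)silyl]-4β-hydroxy-14-nordaucane-8,10-dione | CC(C)[C@]1(O)CC[C@]2(C)C(=O)CC(=O)C[C@H]([Si](C)(C)c3ccccc3)[C@H]21 | intermediate
19 | 6α-[dimethyl(phenyl)silyl]-4β-hydroxy-8-methoxy-14-nordauc-8-en-10-one | CC(C)[C@]1(O)CC[C@]2(C)C(=O)C=C(OC)C[C@H]([Si](C)(C)c3ccccc3)[C@H]21 | intermediate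
20 | 6α-[dimethyl(phenyl)silyl]-8-methoxy-14-nordauc-8-ene-4β,10-diol (C10 epimers) | CC(C)[C@]1(O)CC[C@]2(C)C(O)C=C(OC)C[C@H]([Si](C)(C)c3ccccc3)[C@H]21 | intermediate
21 | 6α-[dimethyl(phenyl)silyl]-4β-hydroxy-14-nordauc-9-en-8-one | CC(C)[C@]1(O)CC[C@]2(C)C=CC(=O)C[C@H]([Si](C)(C)c3ccccc3)[C@H]21 | intermediate
22 | 6α-[dimethyl(phenyl)silyl]dauc-9-ene-4β,8α-diol | CC(C)[C@]1(O)CC[C@]2(C)C=C[C@](C)(O)C[C@H]([Si](C)(C)c3ccccc3)[C@H]21 | intermediate
23 | dauc-9-ene-4β,6α,8α-triol | CC(C)[C@]1(O)CC[C@]2(C)C=C[C@](C)(O)C[C@H](O)[C@H]21 | intermediate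
24 | 4-acetoxybenzoyl chloride | CC(=O)Oc1ccc(cc1)C(Cl)=O | starting material
25 | 4β,8α-dihydroxydauc-9-en-6α-yl 4-acetoxybenzoate | CC(C)[C@]1(O)CC[C@]2(C)C=C[C@](C)(O)C[C@H](OC(=O)c3ccc(OC(C)=O)cc3)[C@H]21 | intermediate
26 | (3R,3aS,4S,6R,8aR)-3,6-dihydroxy-6,8a-dimethyl-3-(propan-2-yl)-1,2,3,3a,4,5,6,8a-octahydroazulen-4-yl 4-hydroxybenzoate (4β,8α-dihydroxydauc-9-en-6α-yl 4-hydroxybenzoate) | CC(C)[C@]1(O)CC[C@]2(C)C=C[C@](C)(O)C[C@H](OC(=O)c3ccc(O)cc3)[C@H]21 | target

**Step count**

Total: 18 steps. Longest linear sequence: 13 steps (1, 3, 4, 5, 6, 11–18, from compound 1).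

**Steps most likely to fail**

Step 11. The ring-B enolate 16 may fail to displace bromide at the congested, α-silyl carbon before proton exchange with C9 or decay of the tether sets in, and the oxy-Cope may discriminate poorly between the two faces of C5 or run sluggishly with the inward Z silyl group. The fallback keeps the same ring-forming annulation, which is known, and closes the C1–C15 bond by radical chemistry. From 9 and 14 the annulation is run as in step 11 but held at −30 °C and quenched with Et3SiCl, which should give the bis(silyl enol ether) F1. Bu3SnH and AIBN in benzene at 80 °C then generate the silylmethyl radical on the tether, which should add 6-exo to C1 on the β face, and hydrogen transfer to C10 gives the bridged siloxane F2. Bu4NF in DMF at 75 °C removes the enol silyl group, the triethylsilyl group and the tether silicon (protodesilylation to the angular methyl), giving the β-hydroxy ketone F3. MsCl/Et3N followed by DBU eliminates to enone 21, where the route is rejoined (steps 12–14 are skipped).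

Step 12. During the prolonged heating that the neopentyl C–Si cleavage needs, the seven-membered 1,3-dione may open by retro-Claisen attack of hydroxide or fluoride at the C10 carbonyl. The fallback never forms the dione. From 17, KN(SiMe3)2 and PhNTf2 should give the dienyl triflate F4 (enolization is possible only toward C9). Pd(OAc)2/PPh3 with HCO2H/Et3N in DMF at 60 °C reduces the C–OTf bond to give the 2-silyloxy-1,3-diene F5. Bu4NF in DMF at 75 °C then frees the enone and protodesilylates the tether in one pot, giving 21 directly (steps 13 and 14 are then not needed).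

Step 15. Facial selectivity may be poor: methyl delivery from the α face would give the C8 epimer. The fallback builds the carbinol from an alkene so that the oxygen, not the carbon, is delivered under substrate direction. From 21, Wittig methylenation (Ph3P=CH2, THF) gives the exocyclic diene F6. Basic-peroxide Tamao–Fleming oxidation as in step 16 gives the 6α alcohol F7. VO(acac)2/t-BuOOH should epoxidize the exocyclic alkene on the α face under direction of the homoallylic 6α hydroxyl, giving the spiro-epoxide F8. LiAlH4 opens the epoxide at its CH2 terminus and gives triol 23, where the route is rejoined.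

**Further compounds**

F1 | step 11 | bis(silyl enol ether): C10 O-triethylsilyl and C8 O-tert-butyldimethylsilyl enol ethers of the ring-expanded bicycle with the bromomethylsilyl ether on C4 | CC(C)[C@]1(O[Si](C)(C)CBr)CCC2=C(O[Si](CC)(CC)CC)CC(O[Si](C)(C)C(C)(C)C)=C[C@H]([Si](C)(C)c3ccccc3)[C@@H]12
F2 | step 11 | siloxane-bridged 10-(triethylsilyloxy) compound (C15 joined through SiMe2 to the 4β oxygen, C10 epimers) | CC(C)[C@]1(O[Si](C)(C)C2)CC[C@@]23C(O[Si](CC)(CC)CC)CC(O[Si](C)(C)C(C)(C)C)=C[C@H]([Si](C)(C)c4ccccc4)[C@@H]13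
F3 | step 11 | 6α-[dimethyl(phenyl)silyl]-4β,10-dihydroxy-14-nordaucan-8-one (C10 epimers) | CC(C)[C@]1(O)CC[C@]2(C)C(O)CC(=O)C[C@H]([Si](C)(C)c3ccccc3)[C@H]21
F4 | step 12 | siloxane-bridged 8-(tert-butyldimethylsilyloxy)-14-nordauca-7,9-dien-10-yl trifluoromethanesulfonate | CC(C)[C@]1(O[Si](C)(C)C2)CC[C@@]23C(OS(=O)(=O)C(F)(F)F)=CC(O[Si](C)(C)C(C)(C)C)=C[C@H]([Si](C)(C)c4ccccc4)[C@@H]13
F5 | step 12 | siloxane-bridged 8-(tert-butyldimethylsilyloxy)-6α-[dimethyl(phenyl)silyl]-14-nordauca-7,9-diene | CC(C)[C@]1(O[Si](C)(C)C2)CC[C@@]23C=CC(O[Si](C)(C)C(C)(C)C)=C[C@H]([Si](C)(C)c4ccccc4)[C@@H]13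
F6 | step 15 | 6α-[dimethyl(phenyl)silyl]dauca-8(14),9-dien-4β-ol | CC(C)[C@]1(O)CC[C@]2(C)C=CC(=C)C[C@H]([Si](C)(C)c3ccccc3)[C@H]21
F7 | step 15 | dauca-8(14),9-diene-4β,6α-diol | CC(C)[C@]1(O)CC[C@]2(C)C=CC(=C)C[C@H](O)[C@H]21
F8 | step 15 | 8α,14-epoxydauc-9-ene-4β,6α-diol | CC(C)[C@]1(O)CC[C@]2(C)C=C[C@@]3(CO3)C[C@H](O)[C@H]21
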